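**Plan**
- Retrosynthesis: after removal of two aryl acetates, the pyranone ring is opened at C3–C4, both carbons becoming chlorides. The open chain is then cut at O1–C2 (phenol + phenacyl bromide) and at the aryl–geranyl bond (aryl bromide + allylstannane).
- Enabling feature: C3 is benzylic (it carries the B ring) and is bonded directly to the aroyl carbon C4 of ring A inside the pyranone ring. C3–C4 can therefore be made from a benzylic radical and an acyl-nickel species, with no enolate of the epimerisable α-aryl ketone.
- Forward: ring A is geranylated, O-alkylated with the B-ring bromoketone, the ketone reduced, the pivalates exchanged for acetates, both OH groups turned into chlorides, and the pyranone ring closed last.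
- Stereochemistry: C3 (S) is set in the ring closure by a chiral bis(oxazoline)–nickel catalyst acting on the racemic chloride. The 2E alkene comes from geranyl bromide.

Key step: step 10

Assumption: the sense of induction of the bis(oxazoline) in the tethered coupling cannot be read from the intermolecular case, so the ligand antipode that delivers 3S is taken from a pilot run with both commercial enantiomers; methyl 5-bromo-2,4-dihydroxybenzoate is used as the catalogue methyl ester of the corresponding acid.

Step 1
Reactants: 1 geranyl bromide
Product: 2 geranyltributylstannane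
Conditions: Bu3SnH, LDA, THF, 0 °C; then 1, −78 °C → rt
Reagents that add atoms: tributyltin hydride, CCCC[SnH](CCCC)CCCC
Why: Tributylstannyllithium displaces the primary allylic bromide by direct SN2 substitution (stannyl anion alkylation), which should keep the 2E geometry and give the linear allylstannane.

Step 2
Reactants: 3 methyl 5-bromo-2,4-dihydroxybenzoate
Product: 4 methyl 5-bromo-2-hydroxy-4-(pivaloyloxy)benzoate
Conditions: PivCl (1.05 equiv), Et3N, CH2Cl2, −10 → 0 °C
Reagents that add atoms: pivaloyl chloride, CC(C)(C)C(=O)Cl
Why: Chemoselective O-acylation, because the 2-hydroxyl is held in a hydrogen bond to the ester carbonyl and one equivalent of acid chloride should take the free, more acidic 4-hydroxyl.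

Step 3
Reactants: 4 methyl 5-bromo-2-hydroxy-4-(pivaloyloxy)benzoate; 2 geranyltributylstannane
Product: 5 methyl 5-[(2E)-3,7-dimethylocta-2,6-dien-1-yl]-2-hydroxy-4-(pivaloyloxy)benzoate
Conditions: Pd(PPh3)4 (5 mol %), DMF, 95 °C
Reagents that add atoms: none
Why: Stille cross-coupling of an aryl bromide with an allylstannane, in which reductive elimination at the unsubstituted allyl terminus should give the linear 2E-geranyl arene while phenol, pivalate and ester are inert to the neutral conditions.

Step 4
Reactants: 6 4'-hydroxy-2'-methoxyacetophenone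
Product: 7 4-acetyl-3-methoxyphenyl pivalate
Conditions: PivCl, Et3N, DMAP (cat.), CH2Cl2, 0 °C → rt
Reagents that add atoms: pivaloyl chloride, CC(C)(C)C(=O)Cl
Why: DMAP-catalysed acylation of a phenol, which masks the phenol for the bromination and alkylation that follow and lowers the electron density of the ring.

Step 5
Reactants: 7 4-acetyl-3-methoxyphenyl pivalate
Product: 8 4-(2-bromoacetyl)-3-methoxyphenyl pivalate
Conditions: CuBr2 (2.1 equiv), EtOAc/CHCl3, reflux
Reagents that add atoms: copper(II) bromide, Br[Cu]Br
Why: Copper(II) bromide α-bromination of an aryl methyl ketone through its enol, which should stop at the monobromide and spare the ring because the acyl group and the acylated 4-oxygen deactivate it.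

Step 6
Reactants: 5 methyl 5-geranyl-2-hydroxy-4-(pivaloyloxy)benzoate; 8 4-(2-bromoacetyl)-3-methoxyphenyl pivalate
Product: 9 methyl 5-geranyl-2-{2-[2-methoxy-4-(pivaloyloxy)phenyl]-2-oxoethoxy}-4-(pivaloyloxy)benzoate
Conditions: K2CO3, acetone, 40 °C
Reagents that add atoms: none
Why: Williamson ether synthesis on a phenacyl bromide, an SN2 electrophile reactive enough for carbonate in acetone, conditions under which the hindered aryl pivalates should not transfer and the keto ester should not condense.

Step 7
Reactants: 9 methyl 5-geranyl-2-{2-[2-methoxy-4-(pivaloyloxy)phenyl]-2-oxoethoxy}-4-(pivaloyloxy)benzoate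
Product: 10 methyl 5-geranyl-2-{2-hydroxy-2-[2-methoxy-4-(pivaloyloxy)phenyl]ethoxy}-4-(pivaloyloxy)benzoate (racemic)
Conditions: NaBH4, THF/MeOH 4:1, −10 °C
Reagents that add atoms: none
Why: Chemoselective borohydride reduction of the aryl ketone beside a methyl ester and aryl pivalates; the new benzylic centre is left racemic on purpose because the later ring closure is stereoconvergent.

Step 8
Reactants: 10 methyl 5-geranyl-2-{2-hydroxy-2-[2-methoxy-4-(pivaloyloxy)phenyl]ethoxy}-4-(pivaloyloxy)benzoate (racemic)
Product: 12 4-acetoxy-2-[2-(4-acetoxy-2-methoxyphenyl)-2-hydroxyethoxy]-5-geranylbenzoic acid (racemic), via lithium salt of the fully deprotected triol acid 11 (not isolated)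
Conditions: LiOH·H2O (6 equiv), degassed THF/H2O, 40 °C; then 0 °C, Ac2O (3 equiv), pH 9–10; cold 1 M HCl to pH 4
Reagents that add atoms: lithium hydroxide, [Li+].[OH-]; acetic anhydride, CC(=O)OC(C)=O
Why: Saponification of the methyl ester and both aryl pivalates followed in the same aqueous base by Schotten–Baumann acetylation, in which only the phenoxides should be acylated while the secondary alcohol stays free and the carboxylate is regenerated from its mixed anhydride, so that the acid-labile free p-hydroxybenzylic alcohol is never isolated.

Step 9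
Reactants: 12 4-acetoxy-2-[2-(4-acetoxy-2-methoxyphenyl)-2-hydroxyethoxy]-5-geranylbenzoic acid (racemic)
Product: 13 4-acetoxy-2-[2-(4-acetoxy-2-methoxyphenyl)-2-chloroethoxy]-5-geranylbenzoyl chloride (racemic)
Conditions: 1-chloro-N,N,2-trimethylprop-1-en-1-amine (2.3 equiv), CH2Cl2, 0 °C → rt; evaporate, toluene azeotrope, use crude at once
Reagents that add atoms: 1-chloro-N,N,2-trimethylprop-1-en-1-amine, CC(C)=C(Cl)N(C)C
Why: The α-chloroenamine turns a carboxylic acid into its chloride and a secondary benzylic alcohol into the alkyl chloride (neutral deoxychlorination) without releasing HCl, so geranyl alkenes and aryl acetates should be untouched, and the para-acetate and β-aryloxy group hold back ionisation of the new C–Cl bond.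

Step 10
Reactants: 13 4-acetoxy-2-[2-(4-acetoxy-2-methoxyphenyl)-2-chloroethoxy]-5-geranylbenzoyl chloride (racemic)
Product: 14 (3S)-7-acetoxy-3-(4-acetoxy-2-methoxyphenyl)-6-geranylchroman-4-one
Conditions: NiCl2·dme (15 mol %), 2,2'-(propane-2,2-diyl)bis(4-phenyl-4,5-dihydrooxazole) (single enantiomer, 18 mol %), Mn powder (3 equiv), 2,6-dimethylbenzoic acid (0.5 equiv), 3 Å MS, DMA/THF 3:7, 20 °C; 13 added by syringe pump to 0.01 M
Reagents that add atoms: none
Why: Proposed new method: nickel(0)–bis(oxazoline), formed by manganese reduction, should insert into the aroyl C–Cl bond, the reduced acyl-nickel species should abstract chlorine from either enantiomer of the tethered benzylic chloride, and the planar C3 radical should recombine at nickel to give a seven-membered acyl–alkyl nickelacycle whose reductive elimination forms C3–C4. The closest known reaction type is the intermolecular nickel/bis(oxazoline)-catalysed enantioconvergent reductive coupling of acid chlorides with racemic secondary benzylic chlorides under manganese in DMA/THF. The pyranone ring closes by C(acyl)–C(sp3) reductive elimination with contraction of the seven-membered nickelacycle to the six-membered ring, formally a 6-exo capture of the benzylic radical by the acyl-nickel centre. C3 is set S by the chiral bis(oxazoline) during radical capture and reductive elimination, both enantiomers of 13 passing through the same radical. The step needs ring closure to beat dimerisation and intermolecular ketone formation, which the four-atom ether tether and slow addition at high dilution should secure, and it needs the benzylic chloride to last until nickel reaches it, which the para-acetate and β-aryloxy group should secure. No base is present, so the α-aryl ketone should not epimerise.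

Step 11
Reactants: 14 (3S)-7-acetoxy-3-(4-acetoxy-2-methoxyphenyl)-6-geranylchroman-4-one
Product: 15 (3S)-6-[(2E)-3,7-dimethylocta-2,6-dien-1-yl]-7-hydroxy-3-(4-hydroxy-2-methoxyphenyl)chroman-4-one
Conditions: NH4OAc (8 equiv), MeOH/H2O 4:1, 20 °C
Reagents that add atoms: none
Why: Ammonium acetate-mediated solvolysis of aryl acetates proceeds at near-neutral pH, far below the basicity needed to enolise C3–H or to open the pyranone by retro-oxa-Michael reaction, so the 3S configuration should be kept.

**Compound list**
1 | geranyl bromide, (2E)-1-bromo-3,7-dimethylocta-2,6-diene | CC(C)=CCC/C(C)=C/CBr | starting material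
2 | geranyltributylstannane, tributyl[(2E)-3,7-dimethylocta-2,6-dien-1-yl]stannane | CCCC[Sn](CCCC)(CCCC)C/C=C(\C)CCC=C(C)C | intermediate
3 | methyl 5-bromo-2,4-dihydroxybenzoate | COC(=O)c1cc(Br)c(O)cc1O | starting material
4 | methyl 5-bromo-2-hydroxy-4-(pivaloyloxy)benzoate | COC(=O)c1cc(Br)c(OC(=O)C(C)(C)C)cc1O | intermediate
5 | methyl 5-[(2E)-3,7-dimethylocta-2,6-dien-1-yl]-2-hydroxy-4-(pivaloyloxy)benzoate | COC(=O)c1cc(C/C=C(\C)CCC=C(C)C)c(OC(=O)C(C)(C)C)cc1O | intermediate
6 | 4'-hydroxy-2'-methoxyacetophenone | COc1cc(O)ccc1C(C)=O | starting material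
7 | 4-acetyl-3-methoxyphenyl pivalate | COc1cc(OC(=O)C(C)(C)C)ccc1C(C)=O | intermediate
8 | 4-(2-bromoacetyl)-3-methoxyphenyl pivalate | COc1cc(OC(=O)C(C)(C)C)ccc1C(=O)CBr | intermediate
9 | methyl 5-geranyl-2-{2-[2-methoxy-4-(pivaloyloxy)phenyl]-2-oxoethoxy}-4-(pivaloyloxy)benzoate | COc1cc(OC(=O)C(C)(C)C)ccc1C(=O)COc1cc(OC(=O)C(C)(C)C)c(C/C=C(\C)CCC=C(C)C)cc1C(=O)OC | intermediate
10 | methyl 5-geranyl-2-{2-hydroxy-2-[2-methoxy-4-(pivaloyloxy)phenyl]ethoxy}-4-(pivaloyloxy)benzoate, racemic | COc1cc(OC(=O)C(C)(C)C)ccc1C(O)COc1cc(OC(=O)C(C)(C)C)c(C/C=C(\C)CCC=C(C)C)cc1C(=O)OC | intermediate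
11 | 5-geranyl-4-hydroxy-2-[2-hydroxy-2-(4-hydroxy-2-methoxyphenyl)ethoxy]benzoic acid, racemic, present in the flask as its lithium salt | COc1cc(O)ccc1C(O)COc1cc(O)c(C/C=C(\C)CCC=C(C)C)cc1C(=O)O | intermediate (not isolated)
12 | 4-acetoxy-2-[2-(4-acetoxy-2-methoxyphenyl)-2-hydroxyethoxy]-5-geranylbenzoic acid, racemic | COc1cc(OC(C)=O)ccc1C(O)COc1cc(OC(C)=O)c(C/C=C(\C)CCC=C(C)C)cc1C(=O)O | intermediate
13 | 4-acetoxy-2-[2-(4-acetoxy-2-methoxyphenyl)-2-chloroethoxy]-5-geranylbenzoyl chloride, racemic | COc1cc(OC(C)=O)ccc1C(Cl)COc1cc(OC(C)=O)c(C/C=C(\C)CCC=C(C)C)cc1C(=O)Cl | intermediate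
14 | (3S)-7-acetoxy-3-(4-acetoxy-2-methoxyphenyl)-6-geranylchroman-4-one | COc1cc(OC(C)=O)ccc1[C@H]1COc2cc(OC(C)=O)c(C/C=C(\C)CCC=C(C)C)cc2C1=O | intermediate
15 | (3S)-6-[(2E)-3,7-dimethylocta-2,6-dien-1-yl]-7-hydroxy-3-(4-hydroxy-2-methoxyphenyl)chroman-4-one | COc1cc(O)ccc1[C@H]1COc2cc(O)c(C/C=C(\C)CCC=C(C)C)cc2C1=O | target

Total step count: 11. Longest linear sequence: 8 steps (for example 3 → 4 → 5 → 9 → 10 → 12 → 13 → 14 → 15).

**Steps most likely to fail**

Step 10 (new method). Ring closure may be outrun by intermolecular coupling or by loss of the benzylic chloride through ionisation or β-aryloxy elimination at nickel, and discrimination of the faces of the C3 radical may be weak. The fallback sets out from 13 and returns at 14. The aroyl chloride is reduced at −78 °C with LiAlH(O-t-Bu)3 (acid chloride to aldehyde reduction) to give 4-acetoxy-2-[2-(4-acetoxy-2-methoxyphenyl)-2-chloroethoxy]-5-geranylbenzaldehyde F1. An N-heterocyclic carbene (thiazolium precatalyst, Cs2CO3, toluene, 60 °C) then turns the aldehyde into its acyl anion equivalent, which is alkylated by the tethered, ionisable benzylic chloride. This carbene-catalysed umpolung alkylation is documented for the closure of 2-(2-haloethoxy)benzaldehydes to chroman-4-ones and for the acylation of benzylic halides. It should give the racemic diacetate rac-7-acetoxy-3-(4-acetoxy-2-methoxyphenyl)-6-geranylchroman-4-one F2. Preparative chromatography on a chiral stationary phase then delivers 14, and the 3R antipode can be racemised with a trace of amidine base and recycled.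

Step 9. Once the acid chloride has formed, the free alcohol may lactonise to the seven-membered benzodioxepinone before it is chlorinated, and the benzylic chloride may eliminate or hydrolyse during concentration. The fallback sets out from 12 and returns at 13. One equivalent of TBSCl with imidazole at 0 °C silylates the carboxyl group to give tert-butyldimethylsilyl 4-acetoxy-2-[2-(4-acetoxy-2-methoxyphenyl)-2-hydroxyethoxy]-5-geranylbenzoate F3. With the acid masked, the alcohol is converted by one equivalent of the α-chloroenamine into tert-butyldimethylsilyl 4-acetoxy-2-[2-(4-acetoxy-2-methoxyphenyl)-2-chloroethoxy]-5-geranylbenzoate F4. Oxalyl chloride with catalytic DMF then exchanges the silyl ester directly for the acid chloride, again without HCl, to give 13.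

Step 11. The C3 configuration may erode by enolisation or reversible ring opening while the hindered 7-acetate is slowly cleaved. The fallback sets out from 14 and returns at 15. It replaces solution solvolysis by enzyme-mediated acyl transfer in a dry, base-free medium: immobilised Candida antarctica lipase B with n-butanol in MTBE at 35 °C moves both acetyl groups to butanol through the acyl-enzyme. No new compound arises (F0).

**Further compounds**
F1 | step 10 | 4-acetoxy-2-[2-(4-acetoxy-2-methoxyphenyl)-2-chloroethoxy]-5-geranylbenzaldehyde, racemic | COc1cc(OC(C)=O)ccc1C(Cl)COc1cc(OC(C)=O)c(C/C=C(\C)CCC=C(C)C)cc1C=O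
F2 | step 10 | rac-7-acetoxy-3-(4-acetoxy-2-methoxyphenyl)-6-geranylchroman-4-one | COc1cc(OC(C)=O)ccc1C1COc2cc(OC(C)=O)c(C/C=C(\C)CCC=C(C)C)cc2C1=O
F3 | step 9 | tert-butyldimethylsilyl 4-acetoxy-2-[2-(4-acetoxy-2-methoxyphenyl)-2-hydroxyethoxy]-5-geranylbenzoate, racemic | COc1cc(OC(C)=O)ccc1C(O)COc1cc(OC(C)=O)c(C/C=C(\C)CCC=C(C)C)cc1C(=O)O[Si](C)(C)C(C)(C)C
F4 | step 9 | tert-butyldimethylsilyl 4-acetoxy-2-[2-(4-acetoxy-2-methoxyphenyl)-2-chloroethoxy]-5-geranylbenzoate, racemic | COc1cc(OC(C)=O)ccc1C(Cl)COc1cc(OC(C)=O)c(C/C=C(\C)CCC=C(C)C)cc1C(=O)O[Si](C)(C)C(C)(C)C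
F0 | step 11 | none | none
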